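**Retrosynthetic overview**

1. Labdane numbering is used: C1–C10 decalin, C11–C16 side chain, C17 on C8, C18/C19 on C4 (C19 oxygenated), C20 on C10. The route rests on ring B (C5–C10): quaternary C10 is bonded to C9, which carries the whole C11–C16 chain, and C9 sits next to C8, which carries C17. Cutting C7–C8 and C9–C10 (Diels–Alder) gives ring-A diene 13 (C1–C7, C18–C20) and alkynyl ketone 17 (C8, C9, C11–C17).
2. Ring A is not built; it comes from 2,6-dimethylcyclohexanone. C4 is set by enantioselective decarboxylative allylation, the allyl group is cut down to C19–OTIPS, and C5 is vinylated through its enol triflate. Ynone 17 comes from methyl hydrogen (R)-3-methylglutarate (C13) and propargyl acetate. Ring B is the only ring closed (step 10).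
3. C17 is carried as CH2OAc instead of CH3, because base would deprotonate the C8=C9–C11=O enone at C12 or C7 and not at C17. After hydrogenation of C5=C6, SmI2 expels the acetate, gives the C8=C17 dienolate regiospecifically, and C9 is protonated.
4. C11 is then deoxygenated, the silyl group is exchanged for the (R)-2-methylbutanoyl group, and the methyl ester is hydrolysed.

Key step: step 10

Assumption: (S)-t-BuPHOX is taken to give the 2S ketone 5, as it does with the enol carbonate of 2-methylcyclohexanone; if the sense were opposite, the R ligand would be used.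

**Step 1**
Reactants: 1 2,6-dimethylcyclohexan-1-one (cis/trans mixture); 2 allyl chloroformate
Product: 4 allyl 2,6-dimethylcyclohex-1-en-1-yl carbonate, via lithium enolate 3 (not isolated)
Conditions: LiHMDS, THF, 0 °C; then 2, −78 °C to rt
Reagents that add atoms: none
Why: The symmetrical ketone can form only one (tetrasubstituted) enolate, and this hindered enolate should be acylated on oxygen by the chloroformate (enol carbonate formation).

**Step 2**
Reactants: 4 allyl 2,6-dimethylcyclohex-1-en-1-yl carbonate
Product: 5 (2S)-2-allyl-2,6-dimethylcyclohexan-1-one (both C6 epimers)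
Conditions: Pd2(dba)3 (2.5 mol %), (S)-t-BuPHOX (6.25 mol %), THF, 25 °C
Reagents that add atoms: none
Why: Decarboxylative asymmetric allylic alkylation (Tsuji allylation): zerovalent palladium ionises the allyl carbonate, CO2 is lost and the PHOX-bound allylpalladium enolate recombines at carbon, the ligand choosing the enolate face and so setting the quaternary carbon (future C4), while the C6 methine needs no control because it becomes trigonal C10 in step 7.

**Step 3**
Reactants: 5 (2S)-2-allyl-2,6-dimethylcyclohexan-1-one
Product: 6 (2S)-2,6-dimethyl-2-[(E)-prop-1-en-1-yl]cyclohexan-1-one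
Conditions: RuHCl(CO)(PPh3)3 (5 mol %), toluene, 110 °C
Reagents that add atoms: none
Why: Ruthenium-hydride alkene isomerisation (hydrometalation/β-hydride elimination) should move the terminal alkene one position to the more substituted, mainly E place, where the quaternary carbon stops further migration; any Z isomer is cleaved to the same aldehyde in step 4.

**Step 4**
Reactants: 6 (2S)-2,6-dimethyl-2-[(E)-prop-1-en-1-yl]cyclohexan-1-one
Product: 8 (1S)-1,3-dimethyl-2-oxocyclohexane-1-carbaldehyde, via ozonide 7 (not isolated)
Conditions: O3, CH2Cl2, −78 °C; then PPh3, −78 °C to rt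
Reagents that add atoms: ozone, [O-][O+]=O
Why: Ozonolysis with reductive work-up cuts the propenyl C=C and leaves the carbon bonded to the quaternary centre as the aldehyde (future C19), the ketone being inert to ozone.

**Step 5**
Reactants: 8 (1S)-1,3-dimethyl-2-oxocyclohexane-1-carbaldehyde
Product: 9 (2S)-2-(hydroxymethyl)-2,6-dimethylcyclohexan-1-one
Conditions: NaBH4 (0.5 equiv), MeOH–CH2Cl2, −78 °C
Reagents that add atoms: none
Why: Chemoselective hydride reduction: the aldehyde is far more electrophilic than the 2,2,6-trisubstituted ketone, and the cold medium should suppress retro-aldol loss of formaldehyde.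

**Step 6**
Reactants: 9 (2S)-2-(hydroxymethyl)-2,6-dimethylcyclohexan-1-one
Product: 10 (2S)-2,6-dimethyl-2-{[tri(propan-2-yl)silyl]oxymethyl}cyclohexan-1-one
Conditions: TIPSOTf, 2,6-lutidine, CH2Cl2, 0 °C
Reagents that add atoms: triisopropylsilyl trifluoromethanesulfonate, CC(C)[Si](OS(=O)(=O)C(F)(F)F)(C(C)C)C(C)C
Why: Silylation of the neopentyl primary alcohol with a silyl triflate and a hindered pyridine base, conditions too weakly basic to trigger retro-aldol cleavage of the β-hydroxy ketone.

**Step 7**
Reactants: 10 (2S)-2,6-dimethyl-2-{[tri(propan-2-yl)silyl]oxymethyl}cyclohexan-1-one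
Product: 12 (6S)-2,6-dimethyl-6-{[tri(propan-2-yl)silyl]oxymethyl}cyclohex-1-en-1-yl trifluoromethanesulfonate, via potassium enolate 11 (not isolated)
Conditions: KHMDS, THF, −78 to 0 °C; then PhNTf2, −78 °C to rt
Reagents that add atoms: N-phenylbis(trifluoromethanesulfonimide), O=S(=O)(N(c1ccccc1)S(=O)(=O)C(F)(F)F)C(F)(F)F
Why: The only α-hydrogen left is on the methyl-bearing carbon (future C10), so a single enolate forms and is sulfonylated on oxygen (enol triflate formation), which also merges the two C6 epimers.

**Step 8**
Reactants: 12 enol triflate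
Product: 13 {[(1R)-1,3-dimethyl-2-vinylcyclohex-2-en-1-yl]methoxy}tri(propan-2-yl)silane
Conditions: tributyl(vinyl)stannane, Pd(PPh3)4 (5 mol %), LiCl, THF, 65 °C
Reagents that add atoms: tributyl(vinyl)stannane, C=C[Sn](CCCC)(CCCC)CCCC
Why: Stille coupling of a hindered cyclohexenyl triflate with a vinylstannane, with LiCl assisting transmetalation, a standard way to 2,6,6-trisubstituted 1-vinylcyclohexenes.

**Step 9**
Reactants: 14 methyl hydrogen (R)-3-methylglutarate; 15 propargyl acetate
Product: 17 methyl (3R)-8-acetoxy-3-methyl-5-oxooct-6-ynoate, via acid chloride 16 (not isolated)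
Conditions: (COCl)2, DMF (cat.), CH2Cl2, 0 °C to rt; evaporate; then 15, PdCl2(PPh3)2 (2 mol %), CuI (4 mol %), Et3N, THF, rt
Reagents that add atoms: none
Why: Acyl Sonogashira coupling: the acid chloride is made and used at or below room temperature (to avoid scrambling through the symmetrical cyclic anhydride) and couples with the copper acetylide of 15, while C13 lies β to both carbonyl groups and is not touched.

**Step 10 (key step)**
Reactants: 13 ring-A diene; 17 ynone
Product: 18 methyl (4R,10R,13R)-17-acetoxy-11-oxo-19-[tri(propan-2-yl)silyloxy]labda-5,8-dien-15-oate (C20 cis to C19)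
Conditions: Me2AlCl (3 equiv), CH2Cl2, −78 to −20 °C
Reagents that add atoms: none
Why: Me2AlCl on the ynone carbonyl lowers its LUMO, and the trialkyl-substituted diene adds in a concerted but asynchronous [4+2] cycloaddition in which the bond from the unhindered terminus C7 to the ynone β-carbon C8 runs ahead of the C9–C10 bond that creates the quaternary carbon. The closest known reaction type is the Diels–Alder addition of 2-methyl-1-vinylcyclohexenes to acetylenic carbonyl dienophiles. Ring B closes as a six-membered 1,4-cyclohexadiene by intermolecular [4+2] annulation across C7 and C10, so there is no endo/exo question and C9 stays trigonal for later protonation. The one new stereocentre, C10, is controlled by C4: the CH2OTIPS group, pseudoaxial to avoid the C5 vinyl group, screens its face, the ynone passes the smaller C18 methyl, and C20 is pushed to the side of C19. The step needs regioselectivity (C9, not C8, bonded to C10), secured by the larger HOMO coefficient and lower hindrance at C7 meeting the electrophilic β-carbon, and facial selectivity, which rests only on the size difference of the two C4 substituents and is the reason for the bulky silyl group. The acetoxymethyl group is no larger than methyl at the reacting carbon and makes the alkyne slightly more electron-poor.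

**Step 11**
Reactants: 18 Diels–Alder adduct
Product: 19 methyl (4R,5S,10R,13R)-17-acetoxy-11-oxo-19-[tri(propan-2-yl)silyloxy]labd-8-en-15-oate
Conditions: H2 (1 atm), 5% Pt/C, EtOAc, rt
Reagents that add atoms: none
Why: Heterogeneous hydrogenation should add to the trisubstituted C5=C6 bond from the face opposite the axial C19 and C20 groups, giving the trans-fused H5, while the tetrasubstituted, carbonyl-conjugated C8=C9 bond is too hindered to compete and platinum is less prone than palladium to allylic C–O hydrogenolysis.

**Step 12**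
Reactants: 19 γ-acetoxy enone
Product: 20 methyl (4R,5S,9R,10R,13R)-11-oxo-19-[tri(propan-2-yl)silyloxy]labd-8(17)-en-15-oate
Conditions: SmI2 (2.5 equiv), THF–MeOH, −78 °C
Reagents that add atoms: none
Why: Reductive elimination of a vinylogous α-acyloxy ketone: electron transfer from SmI2 to the enone expels the γ-acetate and gives the samarium dienolate with the C8=C17 bond regiospecifically, and kinetic protonation at the α-carbon C9 from the face opposite the axial C20 methyl gives the β,γ-unsaturated ketone with H9 trans to C20.

**Step 13**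
Reactants: 20 β,γ-unsaturated ketone
Product: 21 methyl (4R,5S,9R,10R,13R)-11-hydroxy-19-[tri(propan-2-yl)silyloxy]labd-8(17)-en-15-oate (either C11 epimer)
Conditions: NaBH4, MeOH, −20 °C; pH 7 buffer
Reagents that add atoms: none
Why: Borohydride reduction of the C11 ketone, run cold with a buffered work-up and with the product used at once, so that the δ-hydroxy ester does not close to the lactone onto C15.

**Step 14**
Reactants: 21 C11 alcohol
Product: 22 methyl (4R,5S,9R,10R,13R)-11-(phenoxycarbonothioyloxy)-19-[tri(propan-2-yl)silyloxy]labd-8(17)-en-15-oate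
Conditions: PhOC(S)Cl, pyridine, DMAP (cat.), CH2Cl2, 0 °C to rt
Reagents that add atoms: O-phenyl chlorothionoformate, S=C(Cl)Oc1ccccc1
Why: Thioacylation by nucleophilic catalysis (first half of a Barton–McCombie deoxygenation), chosen over xanthate formation with NaH because a free alkoxide could lactonise onto C15.

**Step 15**
Reactants: 22 thionocarbonate
Product: 23 methyl (4R,5S,9R,10S,13R)-19-[tri(propan-2-yl)silyloxy]labd-8(17)-en-15-oate
Conditions: Bu3SnH, AIBN (cat.), toluene, 100 °C
Reagents that add atoms: none
Why: Barton–McCombie radical deoxygenation: the stannyl radical adds to C=S, β-scission gives the secondary C11 radical and Bu3SnH reduces it, any 3-exo closure of this homoallylic radical onto C8=C17 being reversible so that the alkene and C9 are kept.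

**Step 16**
Reactants: 23 silyl ether
Product: 24 methyl (4R,5S,9R,10S,13R)-19-hydroxylabd-8(17)-en-15-oate
Conditions: TBAF, THF, rt
Reagents that add atoms: none
Why: Fluoride cleavage of the silyl ether, which the methyl ester and the exocyclic alkene should tolerate at room temperature.

**Step 17**
Reactants: 24 C19 alcohol; 25 (2R)-2-methylbutanoic acid
Product: 26 methyl (4R,5S,9R,10S,13R)-19-{[(2R)-2-methylbutanoyl]oxy}labd-8(17)-en-15-oate
Conditions: DCC, DMAP (cat.), CH2Cl2, 0 °C to rt
Reagents that add atoms: none
Why: Steglich esterification of the neopentyl primary alcohol; since no acid chloride–amine pair is used, no ketene can form and the α-stereocentre of the acyl group should be kept.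

**Step 18**
Reactants: 26 diester
Product: 28 (4R,5S,9R,10S,13R)-19-{[(2R)-2-methylbutanoyl]oxy}labd-8(17)-en-15-oic acid, via lithium carboxylate 27 (not isolated)
Conditions: LiOH·H2O (1.5 equiv), THF–H2O, 0 °C to rt; then dilute HCl to pH 4
Reagents that add atoms: lithium hydroxide, [Li+].[OH-]
Why: Saponification: hydroxide should attack the unhindered methyl ester much faster than the neopentyl ester of an α-branched acid, and these mild conditions should not epimerise the 2-methylbutanoate.

**Compound list**

Descriptors at C9, C10 and in 16 change along the route only through the CIP rules; the spatial arrangement is that of the target throughout.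

1 | 2,6-dimethylcyclohexan-1-one (cis/trans mixture) | CC1CCCC(C)C1=O | starting material
2 | allyl chloroformate | C=CCOC(=O)Cl | starting material
3 | lithium 2,6-dimethylcyclohex-1-en-1-olate | [Li+].[O-]C1=C(C)CCCC1C | intermediate
4 | allyl 2,6-dimethylcyclohex-1-en-1-yl carbonate (racemic at C6) | C=CCOC(=O)OC1=C(C)CCCC1C | intermediate
5 | (2S)-2-allyl-2,6-dimethylcyclohexan-1-one (both C6 epimers) | C=CC[C@]1(C)CCCC(C)C1=O | intermediate
6 | (2S)-2,6-dimethyl-2-[(E)-prop-1-en-1-yl]cyclohexan-1-one | C/C=C/[C@]1(C)CCCC(C)C1=O | intermediate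
7 | 3-[(1S)-1,3-dimethyl-2-oxocyclohexyl]-5-methyl-1,2,4-trioxolane (ozonide) | CC1OOC(O1)[C@]2(C)CCCC(C)C2=O | intermediate
8 | (1S)-1,3-dimethyl-2-oxocyclohexane-1-carbaldehyde | O=C[C@]1(C)CCCC(C)C1=O | intermediate
9 | (2S)-2-(hydroxymethyl)-2,6-dimethylcyclohexan-1-one | OC[C@]1(C)CCCC(C)C1=O | intermediate
10 | (2S)-2,6-dimethyl-2-{[tri(propan-2-yl)silyl]oxymethyl}cyclohexan-1-one | CC(C)[Si](OC[C@]1(C)CCCC(C)C1=O)(C(C)C)C(C)C | intermediate
11 | potassium (6S)-2,6-dimethyl-6-{[tri(propan-2-yl)silyl]oxymethyl}cyclohex-1-en-1-olate | [K+].[O-]C1=C(C)CCC[C@@]1(C)CO[Si](C(C)C)(C(C)C)C(C)C | intermediate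
12 | (6S)-2,6-dimethyl-6-{[tri(propan-2-yl)silyl]oxymethyl}cyclohex-1-en-1-yl trifluoromethanesulfonate | O=S(=O)(OC1=C(C)CCC[C@@]1(C)CO[Si](C(C)C)(C(C)C)C(C)C)C(F)(F)F | intermediate
13 | {[(1R)-1,3-dimethyl-2-vinylcyclohex-2-en-1-yl]methoxy}tri(propan-2-yl)silane (ring-A diene) | C=CC1=C(C)CCC[C@@]1(C)CO[Si](C(C)C)(C(C)C)C(C)C | intermediate
14 | methyl hydrogen (R)-3-methylglutarate [(3R)-5-methoxy-3-methyl-5-oxopentanoic acid] | OC(=O)C[C@@H](C)CC(=O)OC | starting material
15 | prop-2-yn-1-yl acetate (propargyl acetate) | CC(=O)OCC#C | starting material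
16 | methyl (3S)-5-chloro-3-methyl-5-oxopentanoate | ClC(=O)C[C@@H](C)CC(=O)OC | intermediate
17 | methyl (3R)-8-acetoxy-3-methyl-5-oxooct-6-ynoate | CC(=O)OCC#CC(=O)C[C@@H](C)CC(=O)OC | intermediate
18 | methyl (4R,10R,13R)-17-acetoxy-11-oxo-19-[tri(propan-2-yl)silyloxy]labda-5,8-dien-15-oate | CC(=O)OCC1=C(C(=O)C[C@@H](C)CC(=O)OC)[C@]2(C)CCC[C@@](C)(CO[Si](C(C)C)(C(C)C)C(C)C)C2=CC1 | intermediate
19 | methyl (4R,5S,10R,13R)-17-acetoxy-11-oxo-19-[tri(propan-2-yl)silyloxy]labd-8-en-15-oate | CC(=O)OCC1=C(C(=O)C[C@@H](C)CC(=O)OC)[C@]2(C)CCC[C@@](C)(CO[Si](C(C)C)(C(C)C)C(C)C)[C@H]2CC1 | intermediate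
20 | methyl (4R,5S,9R,10R,13R)-11-oxo-19-[tri(propan-2-yl)silyloxy]labd-8(17)-en-15-oate | C=C1CC[C@@H]2[C@](C)(CO[Si](C(C)C)(C(C)C)C(C)C)CCC[C@@]2(C)[C@@H]1C(=O)C[C@@H](C)CC(=O)OC | intermediate
21 | methyl (4R,5S,9R,10R,13R)-11-hydroxy-19-[tri(propan-2-yl)silyloxy]labd-8(17)-en-15-oate (C11 epimers) | C=C1CC[C@@H]2[C@](C)(CO[Si](C(C)C)(C(C)C)C(C)C)CCC[C@@]2(C)[C@@H]1C(O)C[C@@H](C)CC(=O)OC | intermediate
22 | methyl (4R,5S,9R,10R,13R)-11-(phenoxycarbonothioyloxy)-19-[tri(propan-2-yl)silyloxy]labd-8(17)-en-15-oate (C11 epimers) | C=C1CC[C@@H]2[C@](C)(CO[Si](C(C)C)(C(C)C)C(C)C)CCC[C@@]2(C)[C@@H]1C(OC(=S)Oc3ccccc3)C[C@@H](C)CC(=O)OC | intermediate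
23 | methyl (4R,5S,9R,10S,13R)-19-[tri(propan-2-yl)silyloxy]labd-8(17)-en-15-oate | C=C1CC[C@@H]2[C@](C)(CO[Si](C(C)C)(C(C)C)C(C)C)CCC[C@@]2(C)[C@@H]1CC[C@@H](C)CC(=O)OC | intermediate
24 | methyl (4R,5S,9R,10S,13R)-19-hydroxylabd-8(17)-en-15-oate | C=C1CC[C@@H]2[C@](C)(CO)CCC[C@@]2(C)[C@@H]1CC[C@@H](C)CC(=O)OC | intermediate
25 | (2R)-2-methylbutanoic acid | CC[C@@H](C)C(=O)O | starting material
26 | methyl (4R,5S,9R,10S,13R)-19-{[(2R)-2-methylbutanoyl]oxy}labd-8(17)-en-15-oate | C=C1CC[C@@H]2[C@](C)(COC(=O)[C@H](C)CC)CCC[C@@]2(C)[C@@H]1CC[C@@H](C)CC(=O)OC | intermediate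
27 | lithium (4R,5S,9R,10S,13R)-19-{[(2R)-2-methylbutanoyl]oxy}labd-8(17)-en-15-oate | C=C1CC[C@@H]2[C@](C)(COC(=O)[C@H](C)CC)CCC[C@@]2(C)[C@@H]1CC[C@@H](C)CC(=O)[O-].[Li+] | intermediate
28 | (4R,5S,9R,10S,13R)-19-{[(2R)-2-methylbutanoyl]oxy}labd-8(17)-en-15-oic acid = (3R)-5-[(1R,4aS,5R,8aS)-5,8a-dimethyl-2-methylidene-5-{[(2R)-2-methylbutanoyl]oxymethyl}decahydronaphthalen-1-yl]-3-methylpentanoic acid | C=C1CC[C@@H]2[C@](C)(COC(=O)[C@H](C)CC)CCC[C@@]2(C)[C@@H]1CC[C@@H](C)CC(=O)O | target

**Step count**

Total: 18 steps. Longest linear sequence: 17 steps (steps 1–8, then 10–18); step 9 is the one-step side branch.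

**Steps most likely to fail**

Step 10 (key cycloaddition). Ring closure at the fully substituted terminus C10 may be slow. The diene or the propargylic acetate could then be ionised by the Lewis acid, the third carbonyl group could tie up Me2AlCl, and the ynone may not distinguish the two faces set by C4 well enough. Fallback, without the acetate: acid chloride 16 would be coupled with propynylzinc chloride (from 1-propynylmagnesium bromide and ZnCl2; Pd(PPh3)4, THF, 0 °C) to methyl (3R)-3-methyl-5-oxooct-6-ynoate F1, which has one Lewis-basic site fewer and nothing that can ionise. Cycloaddition of F1 with 13 (1.1–2 equiv Me2AlCl, or neat at 110 °C without Lewis acid) should give methyl (4R,10R,13R)-11-oxo-19-[tri(propan-2-yl)silyloxy]labda-5,8-dien-15-oate F2. Hydrogenation as in step 11 should give methyl (4R,5S,10R,13R)-11-oxo-19-[tri(propan-2-yl)silyloxy]labd-8-en-15-oate F3. The alkene would then be moved photochemically, not by base: on irradiation near 300 nm with a trace of an imidazole base the excited enone takes a hydrogen from C17, the only γ-carbon cis to the carbonyl group, and the dienol ketonises by protonation at C9. This returns to the route at 20.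

Step 12 (reductive deconjugation). Electron transfer to the twisted, weakly conjugated enone may be slow, so that reduction of the C11 carbonyl group could come before loss of acetate, and the β,γ-unsaturated ketone may slip back into conjugation on work-up. Fallback from 19: palladium-catalysed formate hydrogenolysis of the allylic acetate (Pd(OAc)2, PBu3, HCO2NH4, dioxane, 70 °C). Zerovalent palladium ionises the C17–O bond on the open face, and hydride passes from palladium to the more substituted allyl terminus C9. This should give 20 directly, with no electron transfer to the carbonyl group and no new compound.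

Step 11 (hydrogenation). On the metal surface the allylic acetate may be hydrogenolysed, or the C5=C6 bond may migrate into conjugation before it is saturated, and addition to an alkene between two quaternary carbons may be slow. Fallback from 18: hydrogen-atom-transfer hydrogenation (Mn(dpm)3 cat., PhSiH3, tert-butyl hydroperoxide, i-PrOH, rt). The metal hydride gives a hydrogen atom to C6, and the tertiary C5 radical takes the second hydrogen on the face away from C19 and C20. This should give trans-fused 19 without touching allylic C–O bonds and without a new compound.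

**Further compounds**

F1 | step 10 | methyl (3R)-3-methyl-5-oxooct-6-ynoate | CC#CC(=O)C[C@@H](C)CC(=O)OC
F2 | step 10 | methyl (4R,10R,13R)-11-oxo-19-[tri(propan-2-yl)silyloxy]labda-5,8-dien-15-oate | CC1=C(C(=O)C[C@@H](C)CC(=O)OC)[C@]2(C)CCC[C@@](C)(CO[Si](C(C)C)(C(C)C)C(C)C)C2=CC1
F3 | step 10 | methyl (4R,5S,10R,13R)-11-oxo-19-[tri(propan-2-yl)silyloxy]labd-8-en-15-oate | CC1=C(C(=O)C[C@@H](C)CC(=O)OC)[C@]2(C)CCC[C@@](C)(CO[Si](C(C)C)(C(C)C)C(C)C)[C@H]2CC1
F0 | step 12 | none | none
F0 | step 11 | none | none
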